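I wanted to know how much target the flask holds at 2.5 d, and whether red or teal lifts that by more than 2 percentage points.

| setting | west | north-west | flask |
|---|---|---|---|
| substrate | 10 mM | 40 mM | 20 mM |
| gas phase | 5.3 mM (held) | 5.3 mM (held) | 5.3 mM (held) |
| remark | run made earlier | run made earlier |  |
| time |  |  | 2.5 d |

| run | time / h | target / % |
|---|---|---|
| west | 3.00 | 42.5 |
| west | 10.0 | 86.9 |
| west | 15.0 | 81.3 |
| west | 25.0 | 67.2 |
| west | 40.0 | 55.1 |
| west | 50.0 | 47.1 |
| north-west | 8.00 | 48.1 |
| north-west | 15.0 | 64.6 |
| north-west | 25.0 | 57.4 |
| north-west | 30.0 | 54.0 |
| north-west | 40.0 | 46.8 |
| north-west | 50.0 | 40.7 |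

(standard deviation of a reading: 1 percentage point)

- how much target there is at 2.5 d, in percent of the substrate charged
- the change that raises the amount of target at 2.5 d, in percent of the substrate charged most ("none" if none brings more than 2 percentage points) (red / teal / none)
- amount of target at 2.5 d, in percent of the substrate charged, after red

- red: doubling the saturation concentration of gas phase, all else as stated
- teal: doubling the transfer coefficient of the gas phase, all else as stated

- the analysis behind the earlier runs scatters by 1 percentage point, standard deviation
- at the start none of the gas phase is in solution

Past its peak, target P fell in both runs like a first-order loss, so I integrated dP/dt = −k_f P to P(t) = P(25.0 h) exp(−k_f (t − 25.0 h)). The west readings from 25.0 h to 50.0 h gave 0.0142 h⁻¹ for k_f, the fading constant, the pseudo-first-order rate constant at which target falls after its peak. The north-west readings gave 0.0138 h⁻¹. The flask's substrate is twice the west charge and half the north-west one, so I carried the mean of the two readings at 25.0 h forward and reckoned 37.9%.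

Then I turned the question round. To gain 2 points over those 35.0 h, k_f in this flask had to drop to 0.0127 h⁻¹, and both runs faded faster than that. I supposed that the fall uses dissolved gas and that red and teal each raise it, so I expected none. If red doubled k_f from the start, target would take the factor exp(−k_f t) once more, giving 16.1%.

The forecast said 39%, none and 18% after red, where I had 37.9%, none and 16.1%, adding: “Doubling transfer changes little”.

The flask gave 38.9% and none: red changed target by −23 points and teal by −1.2 points, leaving 16.2% after red.

    gas phase ⇌ dissolved gas, rate k1*(csat - [dissolved gas]) (kL = 0.660 h⁻¹)
    substrate + dissolved gas → target (k = 110 M⁻¹ h⁻¹)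
    dissolved gas + target → over-reacted product (k = 3.10 M⁻¹ h⁻¹)
    2 substrate → homo dimer (k = 1.20 M⁻¹ h⁻¹)

For that choice to be wrong, a run had to show a gain above 2 points, and neither change did. On this flask, the factor exp(−k_f t) takes 38.9% to 16.6% beside the 16.2% after red. The neighbouring flask, read at 10 d with all amounts held, gets the same reckoning: 38.9% carried forward with k_f gives 3.02%, and that flask held 2.10%.

The numbers in the tables were computed with constants of no real substance; the scatter is artificial.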